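The target is read as a labdane with a cis A/B fusion: H-5 and CH3-20 lie on one face of ring B, and C1, C4 and the C4 carboxyl on the other. The C9 side chain is cis to CH3-20 (4S,5R,9R,10S,13R).
End game: C8=C17 comes from a C8 ketone. C9–C11 comes from alkylating the C8/C9 enolate, on the face away from ring A, with a C11–C16 iodide made from methyl hydrogen (R)-3-methylglutarate (source of C13).
Key disconnection: ring A is cut at C1–C10 and C4–C5. Ring B becomes the dearomatised guaiacol 6,6-dimethoxy-5-methylcyclohexa-2,4-dienone, and C1–C4 with C18 and C19 become an (E)-2-methylpenta-2,4-dienoate. A Diels–Alder/Cope cascade joins the two.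
Enabling feature: C8, the only functional carbon of ring B, is next to C9. When ring B is written as a cyclohexa-2,4-dienone blocked at C9, C8 is conjugated through C7=C6 to the fusion bond C5=C10, and the cis fusion is what suprafacial addition to C5=C10 delivers.
Ring order: ring B (from the arene), then a temporary bicyclo[2.2.2]octenone, then ring A. An (S)-1-phenylethyl ester on C19 makes the two core antipodes separable and is lost in the hydrogenation.

Key step: step 4

Numbering used in the text (labdane): ring A = C1, C2, C3, C4, C5, C10. Ring B = C5 to C10. The side chain on C9 is C11 to C16 (C15 ester carbon, C16 methyl on C13). C17 is on C8, C18 (methyl) and C19 (carboxyl) are on C4, and C20 is the methyl on C10.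
Assumption: the stereodescriptors of the SMILES are taken literally (cis ring fusion, unlike common labdanes), and 7 and 13 are taken as purchasable.

Step 1
Reactants: 1 acrolein; 2 methylmalonic acid
Product: 4 (2E)-2-methylpenta-2,4-dienoic acid, via aldol adduct 3 (not isolated)
Conditions: pyridine, hydroquinone (trace), 60 °C
Reagents that add atoms: none
Why: Doebner–Knoevenagel condensation, in which aldol addition of the malonic acid to the aldehyde and decarboxylative dehydration of 3 should give the E acid because the remaining carboxyl group ends trans to the vinyl group.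

Step 2
Reactants: 4 (2E)-2-methylpenta-2,4-dienoic acid; 5 (S)-1-phenylethanol
Product: 6 (1S)-1-phenylethyl (2E)-2-methylpenta-2,4-dienoate
Conditions: DCC, DMAP (cat.), CH2Cl2, 0 to 20 °C
Reagents that add atoms: none
Why: Steglich esterification acylates the alcohol oxygen, so the carbinol C–O bond keeps its S configuration and the diene geometry is not disturbed under neutral conditions.

Step 3
Reactants: 7 2-methoxy-3-methylphenol
Product: 8 6,6-dimethoxy-5-methylcyclohexa-2,4-dien-1-one
Conditions: PhI(OAc)2, MeOH, 0 °C; cold NaHCO3 work-up, used at once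
Reagents that add atoms: methanol, CO
Why: Oxidative dearomatisation of a 2-alkoxyphenol with a trivalent iodine reagent, in which methanol attacks the methoxy-bearing ring carbon to give the ortho-quinone monoketal, whose methyl group next to the ketal slows Diels–Alder self-dimerisation.

Step 4
Reactants: 8 6,6-dimethoxy-5-methylcyclohexa-2,4-dien-1-one; 6 (1S)-1-phenylethyl (2E)-2-methylpenta-2,4-dienoate
Product: 10 (1S)-1-phenylethyl (1S,4aR,8aR)-5,5-dimethoxy-1,4a-dimethyl-6-oxo-1,4,4a,5,6,8a-hexahydronaphthalene-1-carboxylate, via bicyclo[2.2.2]octenone cycloadduct 9 (not isolated)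
Conditions: slow addition of 8 to 6, BHT, mesitylene, 80 °C, then 210 °C (sealed tube); chromatography or crystallisation removes the diastereomer with the antipodal core
Reagents that add atoms: none
Why: Thermal cascade of an intermolecular Diels–Alder reaction and a Cope rearrangement, the established way from masked ortho-benzoquinones and 1,3-dienes to cis-decalins: dienone 8 reacts as the 4π partner (C7=C6–C5=C10) with the unhindered terminal vinyl group of 6 to form C1–C10 and a temporary C2–C7 bond (9), and at the higher temperature the 1,5-diene C4=C3–C2–C7–C6=C5 of 9 undergoes the [3,3] shift that forms C4–C5 and cleaves C2–C7. Ring closures: the [4+2] step closes the temporary six-membered ring C10–C1–C2–C7–C6–C5 of the bicyclo[2.2.2]octenone, and the sigmatropic step, forced into a boat transition state by the bicycle, closes ring A (C10–C1–C2–C3–C4–C5) while ring B is released as the C6=C7–C8=O enone. C10 and C5: C4 hangs from the bridge that already holds C1, so both carbons reach the same face of ring B and H-5 and CH3-20 must end cis. C4: the E geometry of 6 (ester trans to C2, methyl cis to C2) is translated by the boat transition state into the carboxylate on the side of C6 and C9 and CH3-18 on the side of H-5. Selectivity needed: the C8 carbonyl polarises the dienone so that the substituted alkene carbon C2 bonds to C7 and the CH2 carbon C1 bonds to the methyl-bearing C10, and the endo rule places the enoate arm under C5=C6 where the Cope shift can reach it. The two faces of 8 are enantiotopic and the remote ester stereocentre is not expected to choose between them, so both core antipodes form as diastereomers and 10 is separated, its absolute configuration being read against the (S)-1-phenylethyl group by crystal structure analysis.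

Step 5
Reactants: 10 cis-fused dienone ketal
Product: 12 (1S)-1-phenylethyl (1S,4aS,8aR)-1,4a-dimethyl-6-oxo-1,4,4a,5,6,8a-hexahydronaphthalene-1-carboxylate, via monomethoxy ketone 11 (not isolated)
Conditions: SmI2 (5 equiv), THF–MeOH, −78 to 0 °C
Reagents that add atoms: none
Why: Reductive cleavage of α-alkoxy ketones by single-electron transfer from divalent samarium, in which each ketyl expels methoxide from C9 and the samarium enolate is protonated by methanol faster than the enone or the ester is reduced, with no stereocentre touched.

Step 6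
Reactants: 13 methyl hydrogen (R)-3-methylglutarate
Product: 14 methyl (3R)-5-hydroxy-3-methylpentanoate
Conditions: BH3·SMe2, THF, 0 to 20 °C; then H2O; used directly
Reagents that add atoms: none
Why: Chemoselective borane reduction of a carboxylic acid beside an ester (acyloxyborane pathway), which leaves the stereocentre that becomes C13 untouched.

Step 7
Reactants: 14 methyl (3R)-5-hydroxy-3-methylpentanoate
Product: 15 methyl (3S)-5-iodo-3-methylpentanoate
Conditions: PPh3, imidazole, I2, CH2Cl2, 0 °C
Reagents that add atoms: iodine, [I][I]
Why: Appel-type iodination by SN2 displacement of the alkoxyphosphonium ion at the primary carbon, two atoms from the stereocentre, whose descriptor changes only because the priorities change.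

Step 8
Reactants: 12 cis-fused dienone; 15 methyl (3S)-5-iodo-3-methylpentanoate
Product: 17 (1S)-1-phenylethyl (1S,4aR,5S,8aR)-5-[(3R)-5-methoxy-3-methyl-5-oxopentyl]-1,4a-dimethyl-6-oxo-1,4,4a,5,6,8a-hexahydronaphthalene-1-carboxylate, via lithium dienolate 16 (not isolated)
Conditions: LiN(iPr)2 (1.1 equiv), THF, −78 °C; DMPU, 15, −78 to −20 °C
Reagents that add atoms: none
Why: Kinetic α′-deprotonation of the cross-conjugated enone (C7 is vinylic, so C9 is the only α-carbon that bears hydrogen) and SN2 enolate alkylation, in which the iodide should approach C9 anti to the pseudoaxial C10–C1 bond on the convex face that carries CH3-20 and H-5, setting C9 with the side chain cis to CH3-20.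

Step 9
Reactants: 17 alkylated dienone ester
Product: 18 (1S,4aR,5S,8aR)-5-[(3R)-5-methoxy-3-methyl-5-oxopentyl]-1,4a-dimethyl-6-oxodecahydronaphthalene-1-carboxylic acid
Conditions: H2 (1 atm), Pd/C, EtOAc–EtOH, 20 °C
Reagents that add atoms: none
Why: Heterogeneous catalytic hydrogenation saturates C6=C7 and C2=C3 without creating a stereocentre and hydrogenolyses the benzylic ester C–O bond, which does not depend on the hindrance at C19, under neutral conditions that do not enolise C9.

Step 10
Reactants: 18 keto acid
Product: 19 (1S,4aS,5R,8aR)-5-[(3R)-5-methoxy-3-methyl-5-oxopentyl]-1,4a-dimethyl-6-methylidenedecahydronaphthalene-1-carboxylic acid (target; 4S,5R,9R,10S,13R in labdane numbering)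
Conditions: Zn, CH2Br2, TiCl4 (reagent pre-formed in THF, excess), CH2Cl2, 0 to 20 °C; aqueous NaHCO3, then citric acid
Reagents that add atoms: dibromomethane, BrCBr
Why: Lombardo methylenation, in which the non-basic gem-dizinc/titanium reagent converts the hindered C8 ketone into C8=C17 without enolisation, so C9 is not scrambled, the methyl ester is left alone and the acid proton only consumes excess reagent.

Compound list
1 | acrolein | C=CC=O | starting material
2 | methylmalonic acid | CC(C(=O)O)C(=O)O | starting material
3 | 2-(1-hydroxyprop-2-en-1-yl)-2-methylpropanedioic acid (aldol adduct, not isolated) | C=CC(O)C(C)(C(=O)O)C(=O)O | intermediate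
4 | (2E)-2-methylpenta-2,4-dienoic acid | C=C/C=C(\C)C(=O)O | intermediate
5 | (S)-1-phenylethanol | C[C@H](O)c1ccccc1 | starting material
6 | (1S)-1-phenylethyl (2E)-2-methylpenta-2,4-dienoate | C=C/C=C(\C)C(=O)O[C@@H](C)c1ccccc1 | intermediate
7 | 2-methoxy-3-methylphenol | COc1c(C)cccc1O | starting material
8 | 6,6-dimethoxy-5-methylcyclohexa-2,4-dien-1-one | COC1(OC)C(C)=CC=CC1=O | intermediate
9 | (1S)-1-phenylethyl (2E)-3-[(1R,4R,7S)-3,3-dimethoxy-4-methyl-2-oxobicyclo[2.2.2]oct-5-en-7-yl]-2-methylprop-2-enoate (endo cycloadduct, not isolated) | O=C1C(OC)(OC)[C@@]2(C)C=C[C@@H]1[C@H](/C=C(\C)C(=O)O[C@@H](C)c3ccccc3)C2 | intermediate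
10 | (1S)-1-phenylethyl (1S,4aR,8aR)-5,5-dimethoxy-1,4a-dimethyl-6-oxo-1,4,4a,5,6,8a-hexahydronaphthalene-1-carboxylate (cis-fused) | O=C1C=C[C@@H]2[C@@](C)(CC=C[C@]2(C)C(=O)O[C@@H](C)c3ccccc3)C1(OC)OC | intermediate
11 | 5-methoxy analogue of 12 (either C9 epimer, not isolated) | O=C1C=C[C@@H]2[C@@](C)(CC=C[C@]2(C)C(=O)O[C@@H](C)c3ccccc3)C1OC | intermediate
12 | (1S)-1-phenylethyl (1S,4aS,8aR)-1,4a-dimethyl-6-oxo-1,4,4a,5,6,8a-hexahydronaphthalene-1-carboxylate | O=C1C=C[C@@H]2[C@@](C)(CC=C[C@]2(C)C(=O)O[C@@H](C)c3ccccc3)C1 | intermediate
13 | methyl hydrogen (R)-3-methylglutarate, (3R)-5-methoxy-3-methyl-5-oxopentanoic acid | OC(=O)C[C@@H](C)CC(=O)OC | starting material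
14 | methyl (3R)-5-hydroxy-3-methylpentanoate | OCC[C@@H](C)CC(=O)OC | intermediate
15 | methyl (3S)-5-iodo-3-methylpentanoate | ICC[C@@H](C)CC(=O)OC | intermediate
16 | lithium C8/C9 dienolate of 12 (not isolated) | [Li]OC=1C=C[C@@H]2[C@@](C)(CC=C[C@]2(C)C(=O)O[C@@H](C)c3ccccc3)C=1 | intermediate
17 | (1S)-1-phenylethyl (1S,4aR,5S,8aR)-5-[(3R)-5-methoxy-3-methyl-5-oxopentyl]-1,4a-dimethyl-6-oxo-1,4,4a,5,6,8a-hexahydronaphthalene-1-carboxylate | O=C1C=C[C@@H]2[C@@](C)(CC=C[C@]2(C)C(=O)O[C@@H](C)c3ccccc3)[C@@H]1CC[C@@H](C)CC(=O)OC | intermediate
18 | (1S,4aR,5S,8aR)-5-[(3R)-5-methoxy-3-methyl-5-oxopentyl]-1,4a-dimethyl-6-oxodecahydronaphthalene-1-carboxylic acid | O=C1CC[C@@H]2[C@@](C)(CCC[C@]2(C)C(=O)O)[C@@H]1CC[C@@H](C)CC(=O)OC | intermediate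
19 | (1S,4aS,5R,8aR)-5-[(3R)-5-methoxy-3-methyl-5-oxopentyl]-1,4a-dimethyl-6-methylidenedecahydronaphthalene-1-carboxylic acid | C=C1CC[C@@H]2[C@@](C)(CCC[C@]2(C)C(=O)O)[C@@H]1CC[C@@H](C)CC(=O)OC | target

Total step count: 10. Longest linear sequence: 7 steps (1, 2, 4, 5, 8, 9, 10).

Steps most likely to fail

Step 4. The Cope shift has to bond a fully substituted alkene terminus close to the C10 quaternary centre. It may stall, so that 9 accumulates or rearomatises by loss of methanol. Self-dimerisation of 8 or polymerisation of 6 may outrun the cycloaddition, and nothing biases the two faces of 8. The fallback sets out from 8 and comes back at 10. Commercial penta-2,4-dienoic acid is esterified with 5 (DCC, DMAP) to (1S)-1-phenylethyl (2E)-penta-2,4-dienoate F1. Heating F1 with 8 as in step 4 gives the demethyl cycloadduct F2, whose Cope shift now ends on a CH terminus and gives the 4-demethyl cis-decalin F3. F3 is deprotonated with LiN(iPr)2 at C4–H, which is both ester α and allylic, and the dienolate is methylated with MeI at C4 on the convex face (the side of H-5), giving 10. In this way the quaternary centre comes from an enolate alkylation instead of the sigmatropic step.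

Step 8. C-alkylation at C9, next to the quaternary C10, may be slow. Possible consequences are proton exchange, O-alkylation, acylation of the enolate by the nearby C19 ester, or deprotonation at C5 with loss of the cis fusion. The fallback sets out from 12 and comes back at 17. Ketone 12 is condensed with Me2NNH2 (AcOH cat.) to the N,N-dimethylhydrazone F4. Its more nucleophilic lithium azaenolate (LiN(iPr)2, THF) is alkylated with 15 on the same convex face to the alkylated hydrazone F5. Two-phase hydrolysis with aqueous oxalic acid then returns 17.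

Step 10. The hindered ketone may react incompletely, the free acid may consume reagent, and any enolisation would epimerise C9, whose two epimers are expected to be close in energy. The fallback sets out from 18 and comes back at 19 by a Peterson olefination. The weakly basic reagent from Me3SiCH2Li and CeCl3 (excess, THF, −78 °C) adds to the ketone faster than to the methyl ester and gives the β-hydroxysilane F6. Anti elimination with aqueous HF in MeCN then gives 19.

Further compounds
F1 | step 4 | (1S)-1-phenylethyl (2E)-penta-2,4-dienoate | C=C/C=C/C(=O)O[C@@H](C)c1ccccc1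
F2 | step 4 | (1S)-1-phenylethyl (2E)-3-[(1R,4R,7S)-3,3-dimethoxy-4-methyl-2-oxobicyclo[2.2.2]oct-5-en-7-yl]prop-2-enoate | O=C1C(OC)(OC)[C@@]2(C)C=C[C@@H]1[C@H](/C=C/C(=O)O[C@@H](C)c3ccccc3)C2
F3 | step 4 | 4-demethyl analogue of 10 (H on C4 in place of CH3-18) | O=C1C=C[C@@H]2[C@@](C)(CC=C[C@@H]2C(=O)O[C@@H](C)c3ccccc3)C1(OC)OC
F4 | step 8 | N,N-dimethylhydrazone of 12 | CN(C)N=C1C=C[C@@H]2[C@@](C)(CC=C[C@]2(C)C(=O)O[C@@H](C)c3ccccc3)C1
F5 | step 8 | N,N-dimethylhydrazone of 17 | CN(C)N=C1C=C[C@@H]2[C@@](C)(CC=C[C@]2(C)C(=O)O[C@@H](C)c3ccccc3)[C@@H]1CC[C@@H](C)CC(=O)OC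
F6 | step 10 | 8-hydroxy-8-[(trimethylsilyl)methyl] adduct of 18 (C8 configuration open) | C[Si](C)(C)CC1(O)CC[C@@H]2[C@@](C)(CCC[C@]2(C)C(=O)O)[C@@H]1CC[C@@H](C)CC(=O)OC
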